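Sunday's run is this very flask, followed up to 3.00 min, so what you want from it is one number that survives the step to the times asked.

- Sunday's: substrate 0.20 M; the very flask that is asked about, followed so far
- flask: substrate 0.20 M; time 6.0 min

- Sunday's (time / min: isomer of the product / %, target / %): 0.250: 1.1, 2.6; 0.417: 2.2, 5.0; 0.667: 3.8, 8.5; 1.00: 5.0, 12.0; 2.00: 9.1, 21.0; 3.00: 11.9, 27.0

(standard deviation of a reading: 0.3 percentage points)

- a reading or a percentage of target counts all its forms, free or not

- ratio of isomer of the product to target at 8.0 s
- ratio of isomer of the product to target at 6.0 min
- which of isomer of the product and target there is more of at 6.0 min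

Read the table across, isomer of the product over target, row by row. The first row gives 0.423 and the last 0.441, but don't call that a rise: a scatter of 0.3 percentage points moves the first ratio by about 0.115 and the last by about 0.0111. The last row is ten times as sharp. So add the columns before you divide, and you get 0.435: this is the split, summed isomer over summed target.

Target climbs from 2.6% to 27.0% of the charge, and the ratio shows no drift. A ratio that stands still needs no rate constant. My reckoning therefore holds the split at 8.0 s and at 6.0 min, and since it is below one, target leads.

The forecast says 0.43 at 8.0 s and 0.44 at 6.0 min, with target ahead, on the ground that “the two products form in a fixed proportion”.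

The flask gives 0.477 at 8.0 s and 0.434 at 6.0 min, with target ahead: 35.3% of the charge against 15.3% of isomer. The split times that target gives 15.4%.

    intermediate → decomposed reagent (k = 0.630 min⁻¹)
    substrate → intermediate (k = 0.260 min⁻¹)
    intermediate ⇌ isomer of the product (K = 2.80, k = 3.20 min⁻¹)
    substrate + target ⇌ idle adduct, settled at all times (K = 2.10 L mol⁻¹)
    intermediate ⇌ target (K = 5.90, k = 6.60 min⁻¹)
    2 substrate → self-condensation product (k = 0.0760 L mol⁻¹ min⁻¹)

The late ratio stands where it does partly because isomer goes back to intermediate: the run without that step ends at 3.29, not 0.434, with isomer ahead. The way back from target is another part: without it the run ends at 0.0439. At 8.0 s the step from isomer back to intermediate is the largest single effect, not the whole reason: without it the ratio reads 0.504, not 0.477. The neighbour flask, at 0.80 M of substrate, starts at 0.468 but ends at 0.364, below the split: the split predicts 14.2% of isomer, and it holds 11.9%. Take the target bound in idle adduct, 6.79% of the charge, out of its target count, and that flask's ratio reads 0.460.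

(The runs were computed on assumed constants; noise was put on by code.)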